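**Retrosynthesis**
1. Moracin Q ← hydrogenolysis of three benzyl ethers ← O‑methylation of the C5 phenol.
2. The C4 side chain (CH2C(=O)iPr) ← a proposed new aromatic Claisen rearrangement of an aryl 1,1‑dimethyl‑2‑silyloxyallyl ether. This is the silyl enol ether of an α‑aryloxy methyl ketone, and it runs from the C5‑O. C6 carries OBn, so C4 is the only free ortho position.
3. The C5‑O comes from Dakin/Baeyer–Villiger oxidation of a 5‑CHO group. The 5‑CHO/6‑OH pair comes from 2,4‑dihydroxy‑5‑iodobenzaldehyde.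
4. Ring order: the furan is formed first (Sonogashira/5‑endo‑dig cyclization with 3,5‑bis(benzyloxy)phenylacetylene). The C5 oxygen and C4 side chain follow, then methylation and global debenzylation.

Assumption: the target has no stereocentres, so "single enantiomer" is moot and no enantiocontrol is needed.

**Route**

**Step 1**
Reactants: 1 (2,4‑dihydroxybenzaldehyde)
Product: 2 (2,4‑dihydroxy‑5‑iodobenzaldehyde)
Conditions: NIS, MeCN, 0 °C → rt, 2 h
Reagents that add atoms: N‑iodosuccinimide, O=C1CCC(=O)N1I (adds I)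
Why: Electrophilic aromatic iodination goes to C5, which is para to the 2‑OH and ortho to the 4‑OH. The carbon between the two OH groups is hindered, and C5 is the known preferred site.

**Step 2**
Reactants: 3 (3,5‑dihydroxybenzaldehyde)
Product: 4 (3,5‑bis(benzyloxy)benzaldehyde)
Conditions: BnBr (2.4 equiv), K2CO3, DMF, 60 °C
Reagents that add atoms: benzyl bromide, BrCc1ccccc1 (adds 2 × Bn)
Why: Williamson O‑benzylation of both phenols.

**Step 3**
Reactants: 4
Product: 5 (1,3‑bis(benzyloxy)‑5‑ethynylbenzene)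
Conditions: dimethyl (1‑diazo‑2‑oxopropyl)phosphonate, K2CO3, MeOH/THF, rt
Reagents that add atoms: Ohira–Bestmann reagent, COP(=O)(OC)C(=[N+]=[N-])C(C)=O (supplies the terminal alkyne carbon)
Why: Ohira–Bestmann homologation of the aldehyde to the terminal alkyne; the benzyl ethers are inert.

**Step 4**
Reactants: 2 (2,4‑dihydroxy‑5‑iodobenzaldehyde) and 5 (1,3‑bis(benzyloxy)‑5‑ethynylbenzene)
Product: 6 (2‑[3,5‑bis(benzyloxy)phenyl]‑6‑hydroxybenzofuran‑5‑carbaldehyde)
Conditions: PdCl2(PPh3)2 (5 mol %), CuI (10 mol %), Et3N, DMF, 80 °C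
Reagents that add atoms: none
Why: Sonogashira coupling at the C–I bond is followed by Cu‑assisted 5‑endo‑dig O‑cyclization. The 4‑OH, ortho to the iodide, closes the furan. The 2‑OH is H‑bonded to the CHO, stays free, and becomes the 6‑OH.

**Step 5**
Reactants: 6
Product: 7 (6‑benzyloxy‑2‑[3,5‑bis(benzyloxy)phenyl]benzofuran‑5‑carbaldehyde)
Conditions: BnBr, K2CO3, DMF, rt
Reagents that add atoms: benzyl bromide, BrCc1ccccc1 (adds Bn)
Why: O‑Benzylation of the 6‑OH blocks that position for the later Claisen step and removes the free phenol before the Dakin step.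

**Step 6**
Reactants: 7
Product: 8 (6‑benzyloxy‑2‑[3,5‑bis(benzyloxy)phenyl]benzofuran‑5‑ol)
Conditions: mCPBA, NaHCO3, CH2Cl2, 0 °C → rt; Na2S2O3 work‑up; then K2CO3, MeOH, rt
Reagents that add atoms: mCPBA, OOC(=O)c1cccc(Cl)c1 (supplies the O atom inserted between the ring and CHO)
Why: Baeyer–Villiger (Dakin‑type) oxidation of an electron‑rich ortho‑alkoxy aryl aldehyde. The aryl group migrates to give the aryl formate, and methanolysis releases the C5 phenol.

**Step 7**
Reactants: 8 and 9 (ethyl 2‑bromo‑2‑methylpropanoate)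
Product: 10 (ethyl 2‑{[6‑benzyloxy‑2‑(3,5‑bis(benzyloxy)phenyl)benzofuran‑5‑yl]oxy}‑2‑methylpropanoate)
Conditions: Cs2CO3, MeCN, 60–80 °C
Reagents that add atoms: compound 9, CCOC(=O)C(C)(C)Br (adds the CMe2CO2Et unit)
Why: Fibrate‑type Williamson etherification of a phenol with an α‑bromoisobutyrate makes the tertiary aryl ether.

**Step 8**
Reactants: 10
Product: 11 (2‑aryloxy‑N‑methoxy‑N,2‑dimethylpropanamide, the Weinreb amide)
Conditions: MeNHOMe·HCl, iPrMgCl, THF, −20 → 0 °C
Reagents that add atoms: N,O‑dimethylhydroxylamine hydrochloride, CNOC.Cl (adds N(OMe)Me)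
Why: Magnesium‑amide aminolysis of the ester (Williams procedure); the benzyl ethers and the benzofuran are untouched.

**Step 9**
Reactants: 11
Product: 12 (3‑aryloxy‑3‑methylbutan‑2‑one: ArO–CMe2–C(=O)CH3)
Conditions: MeMgBr, THF, 0 °C → rt
Reagents that add atoms: methylmagnesium bromide, C[Mg]Br (adds CH3)
Why: Weinreb ketone synthesis; the stable chelate prevents over‑addition to a tertiary alcohol.

**Step 10**
Reactants: 12
Product: 13 (aryl 1,1‑dimethyl‑2‑(tert‑butyldimethylsilyloxy)allyl ether, CH2=C(OTBS)CMe2–OAr)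
Conditions: TBSOTf, Et3N, CH2Cl2, 0 °C
Reagents that add atoms: TBSOTf, CC(C)(C)[Si](C)(C)OS(=O)(=O)C(F)(F)F (adds TBS)
Why: Silyl enol ether formation. Only the CH3 side is enolizable because the other α‑carbon is quaternary, so the regiochemistry is unambiguous.

**Step 11**
Reactants: 13
Product: 14 (1‑[6‑benzyloxy‑2‑(3,5‑bis(benzyloxy)phenyl)‑5‑hydroxybenzofuran‑4‑yl]‑3‑methylbutan‑2‑one)
Conditions: o‑Cl2C6H4, BHT, 180 °C (sealed tube or microwave), 3 h; then TBAF, THF, 0 °C
Reagents that add atoms: none (TBAF only removes TBS and adds H)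
Why: Proposed new method: an aromatic Claisen rearrangement of an aryl 2‑silyloxy‑1,1‑dimethylallyl ether, in which the terminal =CH2 bonds to C4 while the weak tertiary C–O bond breaks.
- The [3,3] shift, followed by rearomatization of the dienone, gives the phenol bearing Ar–CH2–C(OTBS)=CMe2. Fluoride desilylation then protonates the enolate at CMe2 to give the isopropyl ketone directly.
- The closest known reactions are the Claisen of aryl 2‑alkoxyallyl ethers and the Claisen of aryl 1,1‑dimethylallyl ethers that gives prenylarenes.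
- C6 (OBn) and C7a (ring O) block the other ortho and para positions, so C4 is the only site. No stereocentre is involved.

**Step 12**
Reactants: 14
Product: 15 (5‑methoxy‑6‑benzyloxy‑2‑[3,5‑bis(benzyloxy)phenyl]benzofuran with the 4‑(3‑methyl‑2‑oxobutyl) chain)
Conditions: MeI, K2CO3, DMF, rt → 40 °C
Reagents that add atoms: iodomethane, CI (adds CH3)
Why: Williamson methylation of the hindered phenol. K2CO3 is too weak to C‑alkylate the ketone.

**Step 13**
Reactants: 15
Product: 16 (moracin Q)
Conditions: H2 (1 atm), 10 % Pd/C, EtOAc/EtOH, rt, 2–4 h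
Reagents that add atoms: none
Why: Hydrogenolysis of the three aryl benzyl ethers. The methyl ether, ketone and 2,3‑benzofuran double bond survive a short, mild run.

**Compound list**

| No. | Name | SMILES | Role |
|---|---|---|---|
| 1 | 2,4‑dihydroxybenzaldehyde | O=Cc1ccc(O)cc1O | starting material |
| 2 | 2,4‑dihydroxy‑5‑iodobenzaldehyde | O=Cc1cc(I)c(O)cc1O | intermediate |
| 3 | 3,5‑dihydroxybenzaldehyde | O=Cc1cc(O)cc(O)c1 | starting material |
| 4 | 3,5‑bis(benzyloxy)benzaldehyde | O=Cc1cc(OCc2ccccc2)cc(OCc2ccccc2)c1 | intermediate |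
| 5 | 1,3‑bis(benzyloxy)‑5‑ethynylbenzene | C#Cc1cc(OCc2ccccc2)cc(OCc2ccccc2)c1 | intermediate |
| 6 | 2‑[3,5‑bis(benzyloxy)phenyl]‑6‑hydroxybenzofuran‑5‑carbaldehyde | O=Cc1cc2cc(-c3cc(OCc4ccccc4)cc(OCc4ccccc4)c3)oc2cc1O | intermediate |
| 7 | 6‑benzyloxy‑2‑[3,5‑bis(benzyloxy)phenyl]benzofuran‑5‑carbaldehyde | O=Cc1cc2cc(-c3cc(OCc4ccccc4)cc(OCc4ccccc4)c3)oc2cc1OCc1ccccc1 | intermediate |
| 8 | 6‑benzyloxy‑2‑[3,5‑bis(benzyloxy)phenyl]benzofuran‑5‑ol | Oc1cc2cc(-c3cc(OCc4ccccc4)cc(OCc4ccccc4)c3)oc2cc1OCc1ccccc1 | intermediate |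
| 9 | ethyl 2‑bromo‑2‑methylpropanoate | CCOC(=O)C(C)(C)Br | starting material |
| 10 | aryloxy isobutyrate ethyl ester | CCOC(=O)C(C)(C)Oc1cc2cc(-c3cc(OCc4ccccc4)cc(OCc4ccccc4)c3)oc2cc1OCc1ccccc1 | intermediate |
| 11 | aryloxy isobutyramide (Weinreb) | CON(C)C(=O)C(C)(C)Oc1cc2cc(-c3cc(OCc4ccccc4)cc(OCc4ccccc4)c3)oc2cc1OCc1ccccc1 | intermediate |
| 12 | α‑aryloxy methyl ketone, ArO–CMe2–C(=O)CH3 | CC(=O)C(C)(C)Oc1cc2cc(-c3cc(OCc4ccccc4)cc(OCc4ccccc4)c3)oc2cc1OCc1ccccc1 | intermediate |
| 13 | TBS enol ether, ArO–CMe2–C(OTBS)=CH2 | C=C(O[Si](C)(C)C(C)(C)C)C(C)(C)Oc1cc2cc(-c3cc(OCc4ccccc4)cc(OCc4ccccc4)c3)oc2cc1OCc1ccccc1 | intermediate |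
| 14 | 4‑(3‑methyl‑2‑oxobutyl)‑5‑hydroxy tribenzyl ether | CC(C)C(=O)Cc1c(O)c(OCc2ccccc2)cc2oc(-c3cc(OCc4ccccc4)cc(OCc4ccccc4)c3)cc12 | intermediate |
| 15 | 5‑methoxy tribenzyl ether | CC(C)C(=O)Cc1c(OC)c(OCc2ccccc2)cc2oc(-c3cc(OCc4ccccc4)cc(OCc4ccccc4)c3)cc12 | intermediate |
| 16 | moracin Q | COc1c(O)cc2oc(-c3cc(O)cc(O)c3)cc2c1CC(=O)C(C)C | target |

**Totals:** 13 steps in total. The longest linear sequence is 12 steps, running through the alkyne branch: 3 → 4 → 5 → 6 → 7 → 8 → 10 → 11 → 12 → 13 → 14 → 15 → 16 (steps 2, 3, 4, 5, 6, 7, 8, 9, 10, 11, 12, 13). The iodoaldehyde branch (1 → 2, step 1) joins at step 4.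

**Three steps most likely to fail**
1. **Step 11 (proposed new Claisen).** The tertiary C–O bond could ionize or undergo retro‑ene elimination at 180 °C, giving phenol 8 and an enone.
   - Fallback (known chemistry, different approach): from 8, make the propargyl ether with 3‑chloro‑3‑methylbut‑1‑yne (CuI, K2CO3, KI). Lindlar‑reduce it to the 1,1‑dimethylallyl ether and run the known Claisen (~140 °C) to the 4‑prenyl‑5‑ol.
   - Then methylate (MeI), hydroborate with 9‑BBN then H2O2/NaOH (boron goes to the less substituted CH carbon), oxidize the secondary alcohol with DMP to the isopropyl ketone, and hydrogenolyze.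
2. **Step 6 (mCPBA Baeyer–Villiger).** The peracid may epoxidize the electron‑rich 2,3‑benzofuran double bond or over‑oxidize the product phenol.
   - Fallback: run a classical Dakin oxidation (H2O2, NaOH) on the free ortho‑hydroxy aldehyde 6, which uses no electrophilic oxidant, to give the 5,6‑diol.
   - Then selectively benzylate the more acidic 6‑OH (1 equiv BnBr, NaHCO3) to reach 8. The 6‑OH is para to C3a, which is conjugated to the 2‑aryl group through C2=C3, so its phenoxide is better stabilized than the 5‑phenoxide.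
3. **Step 7 (SN2 at a tertiary α‑bromoester with a hindered ortho‑substituted phenol).** Elimination to the methacrylate may compete.
   - Fallback: drop the tertiary‑ether route and allylate 8 (allyl bromide, K2CO3), then use the known allyl Claisen (190 °C) to give the 4‑allyl‑5‑ol.
   - Then cross‑metathesize with 2‑methyl‑2‑butene (Hoveyda–Grubbs II) to the prenyl arene and finish as in the fallback for step 11 (methylate, 9‑BBN, H2O2/NaOH, DMP, hydrogenolysis).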